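**Retrosynthetic overview**
- Feature: the central anisole ring (C1'–C6' of the 7-methoxyflavone, unit 1) is 1,3,4-trisubstituted, with a carbon substituent at C1', the crowded flavon-8''-yl group of unit 2 at C3' and OMe at C4'. A 5-carboxylated 2-pyrone and an aryl methyl ynol ether deliver exactly this pattern after cycloaddition and loss of CO2.
- Target ⇒ bis-benzyl ether ⇒ 1,3-diketone (cyclodehydration closes the pyranone ring of unit 1) ⇒ aryl ester of 2'-hydroxy-4'-methoxyacetophenone (Baker–Venkataraman shift) ⇒ benzoic acid ⇒ methyl benzoate.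
- Methyl benzoate ⇒ methyl coumalate + 8-(methoxyethynyl)flavone: inverse-demand [4+2] cycloaddition forms C2'–C3' and C4'–C5', and CO2 extrusion aromatizes the new ring.
- Ynol ether ⇒ 8-iodo-4',7-bis(benzyloxy)flavone + methoxyethynylzinc chloride (from chloroacetaldehyde dimethyl acetal); the iodide ⇒ 4',7-dihydroxyflavone.
- Ring order: the rings of unit 2 are purchased; the central benzene ring is built in step 4; the pyranone ring of unit 1 is closed in step 8.

Key step: step 4

Remark: the target is drawn without an axial descriptor, so the C3'–C8'' biaryl axis (three ortho oxygen substituents, one ortho hydrogen) is treated as configurationally undefined and no control of axial chirality is attempted.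

**Step 1**
Reactants: 1 4',7-dihydroxyflavone
Product: 2 7-hydroxy-2-(4-hydroxyphenyl)-8-iodochromen-4-one
Conditions: NIS (1.0 equiv), DMF, 0 °C to rt, dark
Reagents that add atoms: N-iodosuccinimide, O=C1CCC(=O)N1I
Why: Electrophilic aromatic iodination should go to C8, which is ortho to both the 7-OH and the ring oxygen O1 (a resorcinol-type position and the usual site of attack in 7-hydroxyflavones), whereas the ring B phenol carries only one activating group and is deactivated by conjugation with C4=O.

**Step 2**
Reactants: 2 7-hydroxy-2-(4-hydroxyphenyl)-8-iodochromen-4-one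
Product: 3 7-benzyloxy-2-(4-benzyloxyphenyl)-8-iodochromen-4-one
Conditions: BnBr (2.5 equiv), K2CO3, DMF, 60 °C
Reagents that add atoms: benzyl bromide, BrCc1ccccc1
Why: Williamson etherification of both acidic phenols is expected to be straightforward and gives ethers that survive organozinc reagents, heat, hydroxide and amide bases.

**Step 3**
Reactants: 3 7-benzyloxy-2-(4-benzyloxyphenyl)-8-iodochromen-4-one; 4 chloroacetaldehyde dimethyl acetal
Product: 7 7-benzyloxy-2-(4-benzyloxyphenyl)-8-(methoxyethynyl)chromen-4-one, via lithium methoxyacetylide 5 (not isolated), via methoxyethynylzinc chloride 6 (not isolated)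
Conditions: 4 (3 equiv), LiNEt2 (9 equiv, from Et2NH and n-BuLi), THF, 0 °C; ZnCl2 (7 equiv), 0 °C; then 3, Pd(PPh3)4 (5 mol %), THF, rt to 50 °C; aq NaHCO3 work-up, Et3N-deactivated silica
Reagents that add atoms: none
Why: Double elimination and metalation of 4 by LiNEt2 gives the lithium alkoxyacetylide, transmetalation to zinc tempers its basicity, and Negishi coupling of this small sp nucleophile with the di-ortho-substituted aryl iodide is a known route to aryl alkoxyacetylenes that should leave the chromone untouched, provided the work-up stays non-acidic so the ynol ether is not hydrated.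

**Step 4**
Reactants: 7 7-benzyloxy-2-(4-benzyloxyphenyl)-8-(methoxyethynyl)chromen-4-one; 8 methyl coumalate
Product: 10 methyl 3-[7-benzyloxy-2-(4-benzyloxyphenyl)-4-oxochromen-8-yl]-4-methoxybenzoate, via bridged bicyclic lactone 9 (not isolated)
Conditions: 8 (3 equiv), toluene, 110 °C, sealed tube, N2
Reagents that add atoms: none
Why: The electron-poor 2-pyrone 8 (diene C3=C4–C5=C6) and the electron-rich ynol ether 7 should combine in an inverse-electron-demand Diels–Alder reaction, the closest known reaction type being the cycloaddition of methyl coumalate with ynamines, ketene acetals and other donor-substituted π systems followed by decarboxylative aromatization to benzoates. The six-membered carbocycle is closed in one bimolecular [4+2] event that forms C2'–C3' (pyrone C6 to the aryl-bearing alkyne carbon) and C4'–C5' (pyrone C3 to the methoxy-bearing carbon), probably asynchronously with the first bond leading. Bridged lactone 9 then expels CO2 by retro-[4+2] cycloreversion at the reaction temperature, so the new ring emerges as a benzene ring with the ester at C1', the flavonyl group at C3' and methoxy at C4'. No stereocentre remains, because the two bridgehead centres of racemic 9 become aromatic carbons. The step needs regiocontrol, and matched polarization supplies it: oxygen donation makes the alkyne carbon β to OMe (the one bonded to the flavone) the nucleophilic terminus, and pyrone C6, β to the ester and δ to the lactone carbonyl, is the electrophilic terminus, so methoxy ends up para to the ester. The methyl ynol ether cannot fragment to a ketene by retro-ene loss of an alkene, and the hindered C3'–C8'' bond is already in place as an unhindered aryl–alkyne bond before the ring is built.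

**Step 5**
Reactants: 10 methyl 3-[7-benzyloxy-2-(4-benzyloxyphenyl)-4-oxochromen-8-yl]-4-methoxybenzoate
Product: 11 3-[7-benzyloxy-2-(4-benzyloxyphenyl)-4-oxochromen-8-yl]-4-methoxybenzoic acid
Conditions: LiOH·H2O (3 equiv), THF/MeOH/H2O, 40 °C; then 1 M HCl to pH 3
Reagents that add atoms: lithium hydroxide, [Li+].[OH-]
Why: Acyl-oxygen saponification of the methyl ester should proceed under mild hydroxide conditions that the ethers tolerate, and any reversible hydroxide opening of the 2-aryl pyranone ring is undone on acidification.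

**Step 6**
Reactants: 11 3-[7-benzyloxy-2-(4-benzyloxyphenyl)-4-oxochromen-8-yl]-4-methoxybenzoic acid; 12 2'-hydroxy-4'-methoxyacetophenone
Product: 13 2-acetyl-5-methoxyphenyl 3-[7-benzyloxy-2-(4-benzyloxyphenyl)-4-oxochromen-8-yl]-4-methoxybenzoate
Conditions: DCC (1.3 equiv), DMAP (0.2 equiv), CH2Cl2, rt
Reagents that add atoms: none
Why: Steglich esterification through the acylpyridinium ion should acylate the hydrogen-bonded phenol of 12 under neutral conditions, the carboxyl group sitting meta to the biaryl bond and therefore unhindered.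

**Step 7**
Reactants: 13 2-acetyl-5-methoxyphenyl 3-[7-benzyloxy-2-(4-benzyloxyphenyl)-4-oxochromen-8-yl]-4-methoxybenzoate
Product: 14 1-{3-[7-benzyloxy-2-(4-benzyloxyphenyl)-4-oxochromen-8-yl]-4-methoxyphenyl}-3-(2-hydroxy-4-methoxyphenyl)propane-1,3-dione
Conditions: LiN(SiMe3)2 (3 equiv), THF, −78 °C to rt; then aq HCl
Reagents that add atoms: none
Why: In the Baker–Venkataraman rearrangement the methyl ketone enolate attacks the neighbouring aryl ester intramolecularly and the acyl group shifts from O to C, a non-nucleophilic amide base being chosen so that neither the ester nor the flavone of unit 2 is attacked.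

**Step 8**
Reactants: 14 1-{3-[7-benzyloxy-2-(4-benzyloxyphenyl)-4-oxochromen-8-yl]-4-methoxyphenyl}-3-(2-hydroxy-4-methoxyphenyl)propane-1,3-dione
Product: 15 7-benzyloxy-2-(4-benzyloxyphenyl)-8-[2-methoxy-5-(7-methoxy-4-oxochromen-2-yl)phenyl]chromen-4-one
Conditions: TsOH·H2O (0.2 equiv), toluene, 100 °C
Reagents that add atoms: none
Why: Acid-catalysed cyclodehydration (attack of the phenol on the distal carbonyl, then loss of water) is the standard closure of o-hydroxyaryl 1,3-diketones to flavones, and it places the methoxy group at C7 of unit 1 while the benzyl ethers should survive the catalytic sulfonic acid.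

**Step 9**
Reactants: 15 7-benzyloxy-2-(4-benzyloxyphenyl)-8-[2-methoxy-5-(7-methoxy-4-oxochromen-2-yl)phenyl]chromen-4-one
Product: 16 7-hydroxy-2-(4-hydroxyphenyl)-8-[2-methoxy-5-(7-methoxy-4-oxochromen-2-yl)phenyl]chromen-4-one (CNP0121664.0)
Conditions: H2 (1 atm), 10% Pd/C, THF/MeOH, rt
Reagents that add atoms: none
Why: Catalytic hydrogenolysis should cleave both aryl benzyl ethers while the two methyl ethers are inert and the vinylogous-ester C2=C3 bonds of the chromones are reduced only slowly at ambient pressure, so the reaction is stopped once debenzylation is complete.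

**Compound list**
1 | 4',7-dihydroxyflavone | O=c1cc(-c2ccc(O)cc2)oc2cc(O)ccc12 | starting material
2 | 7-hydroxy-2-(4-hydroxyphenyl)-8-iodochromen-4-one | O=c1cc(-c2ccc(O)cc2)oc2c(I)c(O)ccc12 | intermediate
3 | 7-benzyloxy-2-(4-benzyloxyphenyl)-8-iodochromen-4-one | O=c1cc(-c2ccc(OCc3ccccc3)cc2)oc2c(I)c(OCc3ccccc3)ccc12 | intermediate
4 | chloroacetaldehyde dimethyl acetal | COC(CCl)OC | starting material
5 | lithium methoxyacetylide (not isolated) | COC#C[Li] | intermediate
6 | methoxyethynylzinc chloride (not isolated) | COC#C[Zn]Cl | intermediate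
7 | 7-benzyloxy-2-(4-benzyloxyphenyl)-8-(methoxyethynyl)chromen-4-one | COC#Cc1c(OCc2ccccc2)ccc2c(=O)cc(-c3ccc(OCc4ccccc4)cc3)oc12 | intermediate
8 | methyl coumalate | COC(=O)c1ccc(=O)oc1 | starting material
9 | methyl 7-[7-benzyloxy-2-(4-benzyloxyphenyl)-4-oxochromen-8-yl]-8-methoxy-3-oxo-2-oxabicyclo[2.2.2]octa-5,7-diene-6-carboxylate (racemic, not isolated) | COC(=O)C1=CC2C(=O)OC1C(c1c(OCc3ccccc3)ccc3c(=O)cc(-c4ccc(OCc5ccccc5)cc4)oc13)=C2OC | intermediate
10 | methyl 3-[7-benzyloxy-2-(4-benzyloxyphenyl)-4-oxochromen-8-yl]-4-methoxybenzoate | COC(=O)c1ccc(OC)c(-c2c(OCc3ccccc3)ccc3c(=O)cc(-c4ccc(OCc5ccccc5)cc4)oc23)c1 | intermediate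
11 | 3-[7-benzyloxy-2-(4-benzyloxyphenyl)-4-oxochromen-8-yl]-4-methoxybenzoic acid | OC(=O)c1ccc(OC)c(-c2c(OCc3ccccc3)ccc3c(=O)cc(-c4ccc(OCc5ccccc5)cc4)oc23)c1 | intermediate
12 | 2'-hydroxy-4'-methoxyacetophenone | CC(=O)c1ccc(OC)cc1O | starting material
13 | 2-acetyl-5-methoxyphenyl 3-[7-benzyloxy-2-(4-benzyloxyphenyl)-4-oxochromen-8-yl]-4-methoxybenzoate | CC(=O)c1ccc(OC)cc1OC(=O)c1ccc(OC)c(-c2c(OCc3ccccc3)ccc3c(=O)cc(-c4ccc(OCc5ccccc5)cc4)oc23)c1 | intermediate
14 | 1-{3-[7-benzyloxy-2-(4-benzyloxyphenyl)-4-oxochromen-8-yl]-4-methoxyphenyl}-3-(2-hydroxy-4-methoxyphenyl)propane-1,3-dione | COc1ccc(C(=O)CC(=O)c2ccc(OC)c(-c3c(OCc4ccccc4)ccc4c(=O)cc(-c5ccc(OCc6ccccc6)cc5)oc34)c2)c(O)c1 | intermediate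
15 | 7-benzyloxy-2-(4-benzyloxyphenyl)-8-[2-methoxy-5-(7-methoxy-4-oxochromen-2-yl)phenyl]chromen-4-one | COc1ccc2c(=O)cc(-c3ccc(OC)c(-c4c(OCc5ccccc5)ccc5c(=O)cc(-c6ccc(OCc7ccccc7)cc6)oc45)c3)oc2c1 | intermediate
16 | 7-hydroxy-2-(4-hydroxyphenyl)-8-[2-methoxy-5-(7-methoxy-4-oxochromen-2-yl)phenyl]chromen-4-one (CNP0121664.0) | COc1ccc2c(=O)cc(-c3ccc(OC)c(-c4c(O)ccc5c(=O)cc(-c6ccc(O)cc6)oc45)c3)oc2c1 | target

**Step count**
Total steps: 9. Longest linear sequence: 9 steps (1 to 16); compounds 4, 8 and 12 enter as purchased partners.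

**Steps most likely to fail**

Step 4 (key cycloaddition). The ynol ether may hydrate or oligomerize faster than it is trapped, the di-ortho-substituted aryl group may slow bond formation at the nucleophilic alkyne carbon, or methyl coumalate may self-condense at the temperature required. The fallback sets out from 3 and comes back at 10. A Suzuki–Miyaura coupling of 3 with commercial [2-methoxy-5-(methoxycarbonyl)phenyl]boronic acid (Pd(OAc)2, SPhos, K3PO4, toluene/H2O, 100 °C) would form the C3'–C8'' bond directly, the dialkylbiarylphosphine ligand being suited to tri-ortho-substituted biaryls. No new intermediate is made (F0).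

Step 3 (ynol ether coupling). Oxidative addition and transmetalation at the doubly flanked iodide may be slow enough that protodeiodination or decomposition of the zinc acetylide wins, or the product may be lost by hydration during isolation. The fallback sets out from 3 and comes back at 7, and builds the triple bond by elimination instead of cross-coupling. Iodine–magnesium exchange of 3 (i-PrMgCl·LiCl, THF, −40 °C) and acylation with 2-methoxy-N-methoxy-N-methylacetamide should give the α-methoxy ketone 7-benzyloxy-2-(4-benzyloxyphenyl)-8-(methoxyacetyl)chromen-4-one F1. Trapping of its chelated lithium enolate (LiN(SiMe3)2, PhNTf2, THF, −78 °C) should give (Z)-1-[7-benzyloxy-2-(4-benzyloxyphenyl)-4-oxochromen-8-yl]-2-methoxyethenyl trifluoromethanesulfonate F2. Anti-elimination of triflate with KOt-Bu (THF, −78 °C to rt) then delivers 7.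

Step 1 (iodination). Attack at C3' of ring B or at C6, or double iodination, may compete and give regioisomers that are hard to separate. The fallback sets out from 1 and comes back at 2, and deactivates ring B before the halogenation. Peracetylation (Ac2O, pyridine) gives 4-(7-acetoxy-4-oxochromen-2-yl)phenyl acetate F3. Selective cleavage of the more labile 7-O-acetyl group (PhSH, imidazole, NMP, 0 °C to rt) gives 4-(7-hydroxy-4-oxochromen-2-yl)phenyl acetate F4. Iodination with NIS in DMF, now directed only by the free 7-OH, gives 4-(7-hydroxy-8-iodo-4-oxochromen-2-yl)phenyl acetate F5, and methanolysis (K2CO3, MeOH, rt) returns 2.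

**Further compounds**
F0 | step 4 | none | none
F1 | step 3 | 7-benzyloxy-2-(4-benzyloxyphenyl)-8-(methoxyacetyl)chromen-4-one | COCC(=O)c1c(OCc2ccccc2)ccc2c(=O)cc(-c3ccc(OCc4ccccc4)cc3)oc12
F2 | step 3 | (Z)-1-[7-benzyloxy-2-(4-benzyloxyphenyl)-4-oxochromen-8-yl]-2-methoxyethenyl trifluoromethanesulfonate | CO/C=C(\OS(=O)(=O)C(F)(F)F)c1c(OCc2ccccc2)ccc2c(=O)cc(-c3ccc(OCc4ccccc4)cc3)oc12
F3 | step 1 | 4-(7-acetoxy-4-oxochromen-2-yl)phenyl acetate | CC(=O)Oc1ccc(-c2cc(=O)c3ccc(OC(C)=O)cc3o2)cc1
F4 | step 1 | 4-(7-hydroxy-4-oxochromen-2-yl)phenyl acetate | CC(=O)Oc1ccc(-c2cc(=O)c3ccc(O)cc3o2)cc1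
F5 | step 1 | 4-(7-hydroxy-8-iodo-4-oxochromen-2-yl)phenyl acetate | CC(=O)Oc1ccc(-c2cc(=O)c3ccc(O)c(I)c3o2)cc1
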